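(The readings were computed for an exercise; the scatter is artificial.)

1. The winter run kept 49.6 % of its left-handed substrate after 8.00 h; the summer run kept 88.2 % after 15.0 h. Both are single readings with their scatter.

in all of them: gas 160 mM (held)

| flask | left-handed substrate | right-handed substrate | temperature | remark | time |
|---|---|---|---|---|---|
| summer | 1.3 M | 1.3 M | −10 °C | run made earlier |  |
| winter | 1.3 M | 1.3 M | 10 °C | run made earlier |  |
| teal | 2.0 M | 2.0 M | −5 °C |  | 20 h |
| green | 2.0 M | 2.0 M | 25 °C |  | 20 h |

| run | time / h | left-handed product / % | left-handed substrate / % |
|---|---|---|---|
| summer | 1.33 | 1.2 | 51.2 |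
| summer | 2.00 | 0.2 | 47.5 |
| summer | 4.00 | 2.2 | 48.0 |
| summer | 6.00 | 5.4 | 46.7 |
| summer | 10.0 | 6.2 | 44.6 |
| summer | 15.0 | 6.4 | 44.1 |
| winter | 0.667 | 4.8 | 47.4 |
| winter | 1.00 | 4.0 | 45.1 |
| winter | 2.00 | 8.7 | 42.1 |
| winter | 3.00 | 9.9 | 37.5 |
| winter | 5.00 | 16.1 | 32.0 |
| winter | 8.00 | 22.4 | 24.8 |

(readings scatter by 1 percentage point)
- coupling partner is single-handed; left-handed substrate and right-handed substrate are mirror images of each other, charged as a racemate, each of them at the stated concentration
- the numbers in the tables scatter by 1 percentage point (one standard deviation)
- at the start none of the gas is in solution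
- the handed part of coupling partner does not stay in what it makes, so the products of the two hands are mirror images too
* the flask with the highest amount of left-handed product, in percent of the left-handed substrate and right-handed substrate together charged ("all alike" if they lie within 1.5 percentage points) (teal / green / all alike)
* final left-handed product, as a percentage of the left-handed substrate and right-handed substrate together charged, in teal
* final left-handed product, as a percentage of the left-handed substrate and right-handed substrate together charged, in green

2. The gas is held, so I freeze the coupling partner and treat the loss of left-handed substrate as pseudo-first-order. Winter gives 0.0876 h⁻¹, summer 0.00837 h⁻¹.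
3. I carry the warming factor 10.5, the winter constant divided by the summer one. I take the logarithm of the constant as straight in temperature.
4. Teal stands a quarter of the way from summer to winter. Its constant is 0.0151 h⁻¹, so I reckon that at 20 h teal keeps 74.0 % of its left-handed substrate. That makes about 13.0 % left-handed product.
5. Green lies above winter, so its constant of 0.510 h⁻¹ is an extrapolation, and I reckon it leaves 0.00372 % of green's left-handed substrate. Watch green's product, not its substrate: at its last reading, winter's left-handed product and left-handed substrate sum to 47.2 % of both substrates charged. I expect green highest, below 0.5 of both substrates charged.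
6. Keep the gas held and the bath steady.

The forecast says green, teal 8 %, green 44 %: “Teal would reach about 27% if nothing stopped it, but −5 °C is probably still stall-limited.” My teal figure differs from it.

The flasks give green as highest, teal 15.0 %, green 32.3 %. Green holds 33.5 % right-handed product beside its left-handed product.

    coupling partner + left-handed substrate → left-handed product (k = 2.40 M⁻¹ h⁻¹, Ea = 67.0 kJ mol⁻¹)
    coupling partner + right-handed substrate → right-handed product (k = 0.120 M⁻¹ h⁻¹, Ea = 58.0 kJ mol⁻¹)
    gas ⇌ coupling partner, rate k3*(csat - [coupling partner]) (kL = 280 h⁻¹)
    coupling partner → decomposed reagent (k = 0.380 h⁻¹, Ea = 99.0 kJ mol⁻¹)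
    left-handed product ⇌ right-handed product (k = 0.270 h⁻¹, Ea = 92.0 kJ mol⁻¹)
    (constants at 25 °C)

Teal kept 69 % of its left-handed substrate, against my 74.0 %. The neighbour repeats teal at −20 °C. The warming factor, taken below summer, gives it 0.00259 h⁻¹. So I reckon 95.0 % of its left-handed substrate stays, and about 2.50 % becomes left-handed product. The neighbour keeps 94 % of that substrate and holds 3.04 % left-handed product.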